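All constants stand for no real mixture; the flask was simulated.

We have to choose the next run.

in all of them: substrate 20 mM

| run | first nucleophile | second nucleophile | remark | time |
|---|---|---|---|---|
| Sunday's | 20.0 mM | 16.0 mM | one stirred flow tank at steady state, fed with the mixture as stated, mean residence time 25 min |  |
| Wednesday's | 20.0 mM (fed, over 12.5 min) | 16.0 mM | all but first nucleophile at the start; first nucleophile goes in evenly over 12.5 min, the run ends at 25 min | 25 min |
| Saturday's | 20.0 mM | 16.0 mM | everything together in a closed stirred flask, run for 25 min | 25 min |
| Friday's | 20.0 mM | 16.0 mM (fed, over 12.5 min) | a stirred flask in which second nucleophile is dosed at a steady rate over 12.5 min without added volume, worked up at 25 min | 25 min |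

    substrate ⇌ intermediate (K1 = 0.191, k1 = 1.43 min⁻¹)
    first nucleophile + intermediate → target (k2 = 2840 L mol⁻¹ min⁻¹)
    second nucleophile + intermediate → other capture product (k3 = 4680 L mol⁻¹ min⁻¹)
    target ⇌ isomer of the product (K4 = 1.6, k4 = 0.179 min⁻¹)
    2 substrate → homo dimer (k5 = 2.80 L mol⁻¹ min⁻¹)
    second nucleophile + target → over-reaction product (k6 = 2.07 L mol⁻¹ min⁻¹)

- percent here means substrate units held: one homo dimer counts as two
- two of one species on the left: rate k times its square, two consumed each time
- the stated concentrations are those of everything mixed, before any reaction; amounts are the same in each set-up
- the feed brings no volume worth counting
- run time (Wednesday's): 25 min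

- the set-up with the highest amount of target at the outlet or at the end, in percent of the substrate put in ("none" if the first two lie within 2 percentage points) (Sunday's / Wednesday's / Saturday's / Friday's / none)
- amount of target at the outlet or at the end, in percent of the substrate put in, Sunday's
- amount of target at the outlet or at the end, in percent of the substrate put in, Wednesday's
- amount of target at the outlet or at the end, in percent of the substrate put in, Saturday's
- amount of target at the outlet or at the end, in percent of the substrate put in, Friday's

The choice hangs on who meets the intermediate, and on how much target survives afterwards. By its forward step, substrate has a half-life of 0.485 min, much shorter than the dosing time of 12.5 min. So in a dosed flask we expect most substrate to react before much of the dosed nucleophile has arrived.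

The three closed flasks share one factor. Target turns into its isomer, and at balance target holds the fraction 1/(1+K4) of the pair, the target share 0.385.

In Saturday's flask both nucleophiles compete from the start. The capture share, our selectivity, is 0.431. Target's forward half-life of 3.87 min is short against 25 min, so we multiply by the target share and expect 16.6%.

In Friday's flask, second nucleophile has reached about 0.895 mM after one mean life of substrate. The capture share therefore rises to 0.931. We treat over-reaction as a correction. Taking c(second nucleophile) as unspent, its sum over time is cD(t1 − tf/2). Target is the part of the pair exposed, so the pair keeps 0.788. That gives 28.2%.

In Wednesday's flask, second nucleophile captures first, but its 16.0 mM is less than the 20 mM of substrate. We give the difference to the first nucleophile and expect 7.69%.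

In Sunday's tank we keep Saturday's capture share as a rough step. Some target also leaves before reaching balance, and the pair's balance in the tank gives a target share of 0.459, above the closed-flask value. We expect 19.8%.

We would run Friday's.

The forecast also names Friday's, with 20.4%, 6.4%, 14.9% and 25.2% for Sunday's, Wednesday's, Saturday's and Friday's, and it starts from this: “The substrate ionises slowly compared with capture of the intermediate”.

The simulation gives Friday's, with 20.4%, 6.53%, 15.1% and 25.7% in the same order.

Target's forward half-life of 3.9 min is shorter than the 21 min of step 6 with Saturday's charge, and it is short against the 25 min of the run. Dividing by the target share, Saturday's 15.1% of target stands for a pair of about 39.2% of the substrate put in, and Friday's 25.7% stands for about 66.8%.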